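## Structural features

The target is a flavone: a benzo ring A fused through C4a–C8a to the 4-pyranone ring C, with the aryl ring B attached by the C2–C1' bond. It has no stereocentre, so nothing stereochemical has to be set or preserved. Ring A carries hydroxyls at C5 (hydrogen-bonded to the C4 carbonyl) and C7 and a 3-methylbut-2-enyl chain at C8, between O7 and the ring oxygen O1. Ring B carries a hydroxyl at C3', the only methyl ether at C4' and the second chain at C5'. The fragile parts are the two trisubstituted alkenes, which add HX or water under acid and close to a 2,2-dimethylchroman where a free phenol is adjacent (the 7-OH/C8 pair), and the electron-rich polyphenol, which oxidises in base and air. The real difficulty is positional: C8 must be taken and not C6, C5' and not C2' or C6', and of four hydroxyls only O4' may be methylated although O7 is more acidic. The key step uses the fact that each chain-bearing carbon is ortho to an oxygen (C8 to O7 on ring A, C5' to O4' on ring B). These two oxygens are the most acidic of the parent tetrahydroxyflavone, so they can be converted into tertiary allyl ethers from which the chains migrate.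

## Logic of the disconnections

10 from 9. The three O–CH2 acetal bonds on O5, O7 and O3' are cut. A fully masked precursor lets the one ether that must stay (O4'–CH3) be made with no competing hydroxyl, and because the three masks are of one kind a single operation ends the synthesis. The forward step must free three phenols without touching the alkenes, which calls for dilute acid in an alcohol.

9 from 8. The O4'–CH3 bond is cut. The methyl group cannot be present earlier because O4' has to carry the ring B chain into the key step. In 8 it is the only free hydroxyl, so no selectivity problem remains. The demand is complete alkylation of a phenol flanked on both sides.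

8 from 7. The O7–CH2 acetal bond is cut. 7 leaves the key step with two free phenols, and the more acidic one (O7) is not the one to be methylated, so it is covered first. An acetal is chosen because it survives carbonate and an alkylating agent and leaves in the last step with the other two. The forward step must take O7 and leave O4' alone, which rests on the lower pKa and lesser crowding of the 7-hydroxyl.

7 from 5 (through 6). The C8–CH2 and C5'–CH2 bonds are cut and each chain is returned, with allylic transposition, to the neighbouring oxygen as a tertiary allyl ether. Both carbon–carbon bonds that 1 lacks are thereby traced to carbon–oxygen bonds at the two most acidic hydroxyls. On ring B the choice of ortho carbon is forced, because C3' is substituted. On ring A the step must choose C8 over C6. For that reason O5 is carried as an acetal and not as a free hydroxyl. A chelated 5-hydroxyl is sometimes credited with steering such shifts to C8, but the bond-fixation argument points the other way (see step 4).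

5 from 4. The O5–CH2 and O3'–CH2 acetal bonds are cut. O3' is blocked so that it cannot be methylated later and nothing can shift between the catechol oxygens; O5 is blocked to remove the hydrogen bond to the carbonyl. One reagent does both. The demand is a base strong enough to open the chelate, which is tolerable because the alkynes are gone at this stage.

4 from 3. No skeletal bond is cut; each vinyl group is traced back to an ethynyl group. Tertiary allyl ethers of phenols are not accessible by direct alkylation, since a prenyl halide reacts at its primary end, whereas tertiary propargyl ethers are. The demand is to stop at the alkene and leave the C2=C3 bond of ring C alone.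

3 from 1 and 2. The O7–C and O4'–C bonds are cut. 1 already contains rings A, B and C with all six oxygens, and 2 supplies each five-carbon unit, so the whole carbon skeleton is bought. The demand is that only the two most acidic of four hydroxyls react.

## Other disconnections considered

Alternative 1: Ring A is taken apart at C8–C8a, C6–C7 and C4a–C8a.
- Forward step: heating 3-ethoxycyclobut-2-en-1-one A1 with the prenyl-substituted silyloxyalkyne A2 would give the phenol A3. The sequence is four-electron ring opening, (2+2) addition across the alkyne, a second ring opening and a 6π closure. In A3 the prenyl carbon lies between the free hydroxyl (the later O1) and the silyl ether (O7), with the ethyl ether at the later C5.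
- In favour: the chain is built into C8 by the connectivity of A2, so the C6/C8 question cannot arise, and the three oxygens emerge differentiated. On regiochemical certainty at ring A this alternative is the better of the two.
- Against: A3 is only a phenol. C4a would still have to be acylated, ring C closed and ring B made with its own chain, for which an oxygen-to-carbon shift from O4' remains the obvious method. An ethyl ether peri to the carbonyl would need BCl3 or similar next to two acid-sensitive alkenes. A2 is a multi-step, moisture-sensitive reagent.
- Comparison: structurally it settles one of the two chain placements and none of the hydroxyl sorting on ring B. Mechanistically it is a pericyclic cascade as predictable as the sigmatropic shift, so the two are equal there. In step economy it is far behind, roughly doubling the 7 steps of the chosen plan, because 1 already contains everything A3 would have to be elaborated into.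

Alternative 2: Ring B is taken apart at C2'–C3' and C1'–C6'.
- Forward step: (4+2) cycloaddition of 3-methoxy-4-(3-methylbut-2-enyl)furan A4 with methyl prop-2-ynoate A5, the methoxy-bearing C2 of the furan bonding to the unsubstituted alkyne carbon. Opening of the oxygen bridge on the side where the methoxy group stabilises the cation would then give the benzoate A6.
- In favour: hydroxyl at C3', methyl ether at C4', chain at C5' and carboxyl at C1' are set in one step. The O3'/O4' distinction is built in, so neither the catechol discrimination of step 1 nor the O7/O4' sorting of steps 5 and 6 would be needed for ring B; on that point it is the better plan. The ester is at the right oxidation level for a Baker–Venkataraman union with a ring A ketone.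
- Against: A4 is not an article of commerce, is acid- and air-sensitive and needs its own multi-step preparation. Two regiochemical events (cycloaddition and bridge opening) must both go the right way. Ring A with its C8 chain is not addressed, and the flavone would still have to be assembled and its phenols protected and unveiled.
- Comparison: structurally it answers ring B only. Mechanistically it is well founded but carries two selectivities where the ring B shift of the chosen plan carries none. In step economy it is longer once the ring A chemistry is added.

Alternative 3: Ring C is cut at O1–C8a and C4–C4a, and then at O1–C2.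
- Forward step: CsF would trigger 1,2-elimination of the silyl triflate A7. The carboxylate of the arylpropiolic acid A8 would add its oxygen to C8a of the strained triple bond, the acyl group would pass to C4a, and the phenoxide would close ring C onto the ynone to give A9.
- In favour: it is the most convergent plan, joining two complete halves and forming ring C in one flask; on convergence it is better. The acetal at C5 polarises the triple bond so that oxygen should add at C8a. A9 is the same compound as 9, so the endgame would be the same single deprotection; on that point the two plans are equal.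
- Against: both chains must already be in place, so the actual problem is only moved into the preparation of A7 and A8. A7 is a hexasubstituted benzene needing a long regiocontrolled synthesis. Strained aryl triple bonds undergo ene and (2+2) reactions with trisubstituted alkenes, and two prenyl groups are present. The C8 chain crowds the carbon that oxygen has to attack.
- Comparison: structurally it solves the union and not the chain placement. Mechanistically it is less secure than a thermal shift in a buffered solvent. In step economy its longest linear sequence could be similar, but the total count would be clearly higher.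

Key step: step 4

Assumption: the C5 oxygen is a spectator position, so 5 and 7 carry it as a methoxymethyl ether while the skeletons and the bonds formed in the key step are unchanged; flavone numbering (O1, C2–C8a, C1'–C6') is used throughout.

Step 1
Reactants: 1 luteolin (2-(3,4-dihydroxyphenyl)-5,7-dihydroxychromen-4-one); 2 3-chloro-3-methylbut-1-yne
Product: 3 5-hydroxy-2-[3-hydroxy-4-(2-methylbut-3-yn-2-yloxy)phenyl]-7-(2-methylbut-3-yn-2-yloxy)chromen-4-one
Conditions: 2 (2.4 equiv), K2CO3 (2.2 equiv), KI (0.2 equiv), CuI (5 mol%), degassed DMF, 40 °C, Ar
Reagents that add atoms: none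
Why: Copper-catalysed O-propargylation of phenoxides by a tertiary propargyl chloride; with two equivalents of carbonate only the 7-OH (para to the C4 carbonyl) and the 4'-OH (conjugated to it through C2=C3) are ionised, while the 3'-OH is less acidic and the 5-OH is chelated. Exclusion of air protects the catechol.

Step 2
Reactants: 3 5-hydroxy-2-[3-hydroxy-4-(2-methylbut-3-yn-2-yloxy)phenyl]-7-(2-methylbut-3-yn-2-yloxy)chromen-4-one
Product: 4 5-hydroxy-2-[3-hydroxy-4-(2-methylbut-3-en-2-yloxy)phenyl]-7-(2-methylbut-3-en-2-yloxy)chromen-4-one
Conditions: H2 (1 atm), Pd/CaCO3 poisoned with Pb(OAc)2, quinoline, EtOAc, rt, stopped after two equivalents of H2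
Reagents that add atoms: none
Why: Semihydrogenation of terminal alkynes over poisoned palladium stops at the alkene; the C2=C3 bond of the pyranone and the tertiary C–O bonds should not react. Doing this before step 3 keeps the acidic alkyne C–H away from NaH.

Step 3
Reactants: 4 5-hydroxy-2-[3-hydroxy-4-(2-methylbut-3-en-2-yloxy)phenyl]-7-(2-methylbut-3-en-2-yloxy)chromen-4-one
Product: 5 5-(methoxymethoxy)-2-[3-(methoxymethoxy)-4-(2-methylbut-3-en-2-yloxy)phenyl]-7-(2-methylbut-3-en-2-yloxy)chromen-4-one
Conditions: NaH (2.6 equiv), MOMCl (2.8 equiv), DMF, 0 °C to rt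
Reagents that add atoms: chloromethyl methyl ether, COCCl
Why: Williamson-type acetal formation; NaH is needed to break the O5–H···O=C4 chelate, and the tertiary allyl ethers are inert to it. An acetal on O3' cannot migrate to O4' later, unlike a silyl or acyl group.

Step 4
Reactants: 5 5-(methoxymethoxy)-2-[3-(methoxymethoxy)-4-(2-methylbut-3-en-2-yloxy)phenyl]-7-(2-methylbut-3-en-2-yloxy)chromen-4-one
Product: 7 7-hydroxy-2-[4-hydroxy-3-(methoxymethoxy)-5-(3-methylbut-2-enyl)phenyl]-5-(methoxymethoxy)-8-(3-methylbut-2-enyl)chromen-4-one, via bis(cyclohexadienone) tautomer 6 (not isolated)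
Conditions: PhNEt2 (degassed), 140 °C, Ar
Reagents that add atoms: none
Why: Each aryl 2-methylbut-3-en-2-yl ether should undergo a concerted suprafacial [3,3] shift through a chair-like six-membered transition state in which the terminal CH2 bonds to the ortho carbon as the O–C(CH3)2 bond breaks, so the tertiary ether arrives with allylic inversion as the linear 3-methylbut-2-enyl chain, and the two dienones (drawn together as 6) enolise to the phenols of 7. This is the aromatic Claisen rearrangement of aryl 1,1-dimethylallyl ethers, the standard route to ortho-prenylphenols, applied twice in one substrate; the geminal methyl groups bring the temperature down to about 130–150 °C. No ring is closed and no stereocentre survives, because the sp3 carbons C8 and C5' of 6 are erased on tautomerisation. On ring B only C5' can accept the chain, since C3' carries the acetal and a shift to it would give a dienone that cannot enolise and reverts. On ring A the chain must go to C8 and not C6, which is why O5 is an acetal: without a hydrogen bond to the C4 carbonyl the bond fixation is that of the 4-pyranone (C4a=C8a, hence C7=C8), which is what sends 7-allyloxychromones to C8. A chelated 5-hydroxyl would instead favour C4a=C5 and C6=C7 and open the C6 path, as ethers of 2,4-dihydroxyacetophenone migrate next to the chelated hydroxyl. The acetal, turned away from the carbonyl, also leans over C6 and hinders it. The basic solvent buffers the new phenols, so acetal loss and chroman formation at the 7-OH/C8 pair should not compete; Eu(fod)3 is avoided because it would bind the C4=O/O5 site.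

Step 5
Reactants: 7 7-hydroxy-2-[4-hydroxy-3-(methoxymethoxy)-5-(3-methylbut-2-enyl)phenyl]-5-(methoxymethoxy)-8-(3-methylbut-2-enyl)chromen-4-one
Product: 8 2-[4-hydroxy-3-(methoxymethoxy)-5-(3-methylbut-2-enyl)phenyl]-5,7-bis(methoxymethoxy)-8-(3-methylbut-2-enyl)chromen-4-one
Conditions: MOMCl (1.05 equiv), K2CO3 (1.1 equiv), acetone, 0 °C
Reagents that add atoms: chloromethyl methyl ether, COCCl
Why: Chemoselective O-alkylation of the more acidic phenol: the 7-OH is a vinylogous carboxylic acid with one ortho substituent, while the 4'-OH is less acidic and flanked on both sides. An acetal is preferred to a silyl ether because it is inert to carbonate and MeI in step 6 and leaves with the other two in step 7.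

Step 6
Reactants: 8 2-[4-hydroxy-3-(methoxymethoxy)-5-(3-methylbut-2-enyl)phenyl]-5,7-bis(methoxymethoxy)-8-(3-methylbut-2-enyl)chromen-4-one
Product: 9 2-[4-methoxy-3-(methoxymethoxy)-5-(3-methylbut-2-enyl)phenyl]-5,7-bis(methoxymethoxy)-8-(3-methylbut-2-enyl)chromen-4-one
Conditions: MeI (3 equiv), K2CO3 (2 equiv), DMF, rt
Reagents that add atoms: iodomethane, CI
Why: Williamson methylation of the only free hydroxyl; a small electrophile in a dipolar solvent should overcome the double ortho substitution, and no other site can react.

Step 7
Reactants: 9 2-[4-methoxy-3-(methoxymethoxy)-5-(3-methylbut-2-enyl)phenyl]-5,7-bis(methoxymethoxy)-8-(3-methylbut-2-enyl)chromen-4-one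
Product: 10 5,7-dihydroxy-2-[3-hydroxy-4-methoxy-5-(3-methylbut-2-enyl)phenyl]-8-(3-methylbut-2-enyl)chromen-4-one
Conditions: HCl (0.3 M in MeOH), 0 °C to 40 °C
Reagents that add atoms: none
Why: Acid-catalysed transacetalisation of three aryl methoxymethyl ethers to methanol; the peri acetal on O5 leaves first. Dilute acid and moderate temperature are chosen to spare the prenyl groups, which are routinely carried through this kind of deprotection.

Compound list
1 | luteolin, 2-(3,4-dihydroxyphenyl)-5,7-dihydroxychromen-4-one | O=c1cc(-c2ccc(O)c(O)c2)oc2cc(O)cc(O)c12 | starting material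
2 | 3-chloro-3-methylbut-1-yne | CC(C)(Cl)C#C | starting material
3 | 5-hydroxy-2-[3-hydroxy-4-(2-methylbut-3-yn-2-yloxy)phenyl]-7-(2-methylbut-3-yn-2-yloxy)chromen-4-one | C#CC(C)(C)Oc1cc(O)c2c(c1)oc(-c1ccc(OC(C)(C)C#C)c(O)c1)cc2=O | intermediate
4 | 5-hydroxy-2-[3-hydroxy-4-(2-methylbut-3-en-2-yloxy)phenyl]-7-(2-methylbut-3-en-2-yloxy)chromen-4-one | C=CC(C)(C)Oc1cc(O)c2c(c1)oc(-c1ccc(OC(C)(C)C=C)c(O)c1)cc2=O | intermediate
5 | 5-(methoxymethoxy)-2-[3-(methoxymethoxy)-4-(2-methylbut-3-en-2-yloxy)phenyl]-7-(2-methylbut-3-en-2-yloxy)chromen-4-one | C=CC(C)(C)Oc1cc(OCOC)c2c(c1)oc(-c1ccc(OC(C)(C)C=C)c(OCOC)c1)cc2=O | intermediate (precursor of the key step)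
6 | 5-(methoxymethoxy)-2-[5-(methoxymethoxy)-3-(3-methylbut-2-enyl)-4-oxocyclohexa-1,5-dien-1-yl]-8-(3-methylbut-2-enyl)-8H-chromene-4,7-dione (C8 and C5' undefined, lost on enolisation) | COCOC1=CC(=O)C(CC=C(C)C)C2=C1C(=O)C=C(O2)C1=CC(CC=C(C)C)C(=O)C(OCOC)=C1 | intermediate (not isolated)
7 | 7-hydroxy-2-[4-hydroxy-3-(methoxymethoxy)-5-(3-methylbut-2-enyl)phenyl]-5-(methoxymethoxy)-8-(3-methylbut-2-enyl)chromen-4-one | COCOc1cc(O)c(CC=C(C)C)c2oc(-c3cc(CC=C(C)C)c(O)c(OCOC)c3)cc(=O)c12 | intermediate (product of the key step)
8 | 2-[4-hydroxy-3-(methoxymethoxy)-5-(3-methylbut-2-enyl)phenyl]-5,7-bis(methoxymethoxy)-8-(3-methylbut-2-enyl)chromen-4-one | COCOc1cc(OCOC)c(CC=C(C)C)c2oc(-c3cc(CC=C(C)C)c(O)c(OCOC)c3)cc(=O)c12 | intermediate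
9 | 2-[4-methoxy-3-(methoxymethoxy)-5-(3-methylbut-2-enyl)phenyl]-5,7-bis(methoxymethoxy)-8-(3-methylbut-2-enyl)chromen-4-one | COCOc1cc(OCOC)c(CC=C(C)C)c2oc(-c3cc(CC=C(C)C)c(OC)c(OCOC)c3)cc(=O)c12 | intermediate
10 | 5,7-dihydroxy-2-[3-hydroxy-4-methoxy-5-(3-methylbut-2-enyl)phenyl]-8-(3-methylbut-2-enyl)chromen-4-one | COc1c(O)cc(-c2cc(=O)c3c(O)cc(O)c(CC=C(C)C)c3o2)cc1CC=C(C)C | target

Total step count: 7. Longest linear sequence: 7 steps (1 to 10).

Least certain steps

Step 4 (key step).
- What may go wrong: partial delivery of the ring A chain to C6, because both ortho carbons of O7 are free and the preference rests on bond fixation and the bulk of the O5 acetal, not on a blocked position. Heterolysis of the O7–C(CH3)2 bond may also compete, since the 7-oxygen is the conjugate base of a vinylogous acid; that would strip the chain or return it unselectively.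
- Fallback (sets out from 1, comes back at 10): the ring A chain is brought in from O5 instead of O7.
 - 1 is protected at its most acidic hydroxyl (MOMCl 1.0 equiv, K2CO3 1.0 equiv, acetone, 0 °C) to the 7-O-methoxymethyl ether F1.
 - F1 is alkylated at O4' with 2 (K2CO3, KI, CuI, DMF) to the 4'-O-(2-methylbut-3-yn-2-yl) ether F2.
 - O3' is capped (MOMCl, i-Pr2NEt, CH2Cl2) to the 7,3'-bis(methoxymethyl) ether F3.
 - The chelated O5 is alkylated (1-bromo-3-methylbut-2-ene, K2CO3, DMF, 50 °C) to the 5-O-(3-methylbut-2-enyl) ether F4.
 - Semihydrogenation (H2, Pd/CaCO3 poisoned with Pb(OAc)2, quinoline) gives the 4'-O-(2-methylbut-3-en-2-yl) ether F5.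
 - Heating F5 with Eu(fod)3 and NaHCO3 in PhCl at 85 °C should carry the O5 chain to C6 and on to C8 (para-Claisen–Cope sequence, two inversions, the established entry to 8-prenyl-5-hydroxyflavones) and the O4' chain to C5', giving the 5,4'-dihydroxy-8,5'-diprenyl compound F6.
 - MeI and K2CO3 should methylate O4' only, the 5-hydroxyl being chelated, to the 4'-methyl ether F7, and methanolic HCl then gives 10.

Step 1.
- What may go wrong: alkylation spilling over to O3', since the catechol oxygens differ by only a few pKa units, and oxidation of the catechol under basic copper conditions.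
- Fallback (sets out from 1, comes back at 4): the tertiary allyl ethers are made directly by palladium π-allyl chemistry, skipping the alkyne stage. tert-Butyl 2-methylbut-3-en-2-yl carbonate F8 (from 2-methylbut-3-en-2-ol and di-tert-butyl dicarbonate) is ionised by Pd(PPh3)4 (5 mol%) in THF/DMF at 0 °C. The tert-butoxide released deprotonates only as many hydroxyls as allyl units are delivered, the most acidic first, and the phenoxide attacks the more substituted allyl terminus under kinetic control. No excess base and no copper are present.

Step 7.
- What may go wrong: acid-promoted closure of the C8 chain onto the freed 7-hydroxyl (chroman formation) and Markovnikov addition of HCl or methanol to the alkenes, because the tertiary cation of a prenyl group forms easily and the O3' acetal is the slowest to leave.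
- Fallback (sets out from 7, comes back at 10): O7 is masked with a base-labile group so that the acid step never meets a phenol next to a prenyl chain.
 - Pivaloyl chloride (1.05 equiv, Et3N, CH2Cl2, −20 °C) should acylate the more acidic, singly flanked 7-OH to the 7-O-pivalate F9.
 - MeI and K2CO3 give the 4'-methyl ether F10.
 - Methanolic HCl removes the two acetals to the 5,3'-dihydroxy 7-O-pivalate F11.
 - K2CO3 in MeOH at rt then frees O7 to give 10.
 - The sequence also offers a sterically governed way of singling out O7 should step 5 discriminate poorly.

Further compounds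
F1 | step 4 | 2-(3,4-dihydroxyphenyl)-5-hydroxy-7-(methoxymethoxy)chromen-4-one | COCOc1cc(O)c2c(c1)oc(-c1ccc(O)c(O)c1)cc2=O
F2 | step 4 | 5-hydroxy-2-[3-hydroxy-4-(2-methylbut-3-yn-2-yloxy)phenyl]-7-(methoxymethoxy)chromen-4-one | COCOc1cc(O)c2c(c1)oc(-c1ccc(OC(C)(C)C#C)c(O)c1)cc2=O
F3 | step 4 | 5-hydroxy-7-(methoxymethoxy)-2-[3-(methoxymethoxy)-4-(2-methylbut-3-yn-2-yloxy)phenyl]chromen-4-one | COCOc1cc(O)c2c(c1)oc(-c1ccc(OC(C)(C)C#C)c(OCOC)c1)cc2=O
F4 | step 4 | 7-(methoxymethoxy)-2-[3-(methoxymethoxy)-4-(2-methylbut-3-yn-2-yloxy)phenyl]-5-(3-methylbut-2-enyloxy)chromen-4-one | COCOc1cc(OCC=C(C)C)c2c(c1)oc(-c1ccc(OC(C)(C)C#C)c(OCOC)c1)cc2=O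
F5 | step 4 | 7-(methoxymethoxy)-2-[3-(methoxymethoxy)-4-(2-methylbut-3-en-2-yloxy)phenyl]-5-(3-methylbut-2-enyloxy)chromen-4-one | COCOc1cc(OCC=C(C)C)c2c(c1)oc(-c1ccc(OC(C)(C)C=C)c(OCOC)c1)cc2=O
F6 | step 4 | 5-hydroxy-2-[4-hydroxy-3-(methoxymethoxy)-5-(3-methylbut-2-enyl)phenyl]-7-(methoxymethoxy)-8-(3-methylbut-2-enyl)chromen-4-one | COCOc1cc(O)c2c(c1CC=C(C)C)oc(-c1cc(CC=C(C)C)c(O)c(OCOC)c1)cc2=O
F7 | step 4 | 5-hydroxy-2-[4-methoxy-3-(methoxymethoxy)-5-(3-methylbut-2-enyl)phenyl]-7-(methoxymethoxy)-8-(3-methylbut-2-enyl)chromen-4-one | COCOc1cc(O)c2c(c1CC=C(C)C)oc(-c1cc(CC=C(C)C)c(OC)c(OCOC)c1)cc2=O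
F8 | step 1 | tert-butyl 2-methylbut-3-en-2-yl carbonate | C=CC(C)(C)OC(=O)OC(C)(C)C
F9 | step 7 | [2-[4-hydroxy-3-(methoxymethoxy)-5-(3-methylbut-2-enyl)phenyl]-5-(methoxymethoxy)-8-(3-methylbut-2-enyl)-4-oxochromen-7-yl] 2,2-dimethylpropanoate | COCOc1cc(OC(=O)C(C)(C)C)c(CC=C(C)C)c2oc(-c3cc(CC=C(C)C)c(O)c(OCOC)c3)cc(=O)c12
F10 | step 7 | [2-[4-methoxy-3-(methoxymethoxy)-5-(3-methylbut-2-enyl)phenyl]-5-(methoxymethoxy)-8-(3-methylbut-2-enyl)-4-oxochromen-7-yl] 2,2-dimethylpropanoate | COCOc1cc(OC(=O)C(C)(C)C)c(CC=C(C)C)c2oc(-c3cc(CC=C(C)C)c(OC)c(OCOC)c3)cc(=O)c12
F11 | step 7 | [5-hydroxy-2-[3-hydroxy-4-methoxy-5-(3-methylbut-2-enyl)phenyl]-8-(3-methylbut-2-enyl)-4-oxochromen-7-yl] 2,2-dimethylpropanoate | CC(C)(C)C(=O)Oc1cc(O)c2c(c1CC=C(C)C)oc(-c1cc(CC=C(C)C)c(OC)c(O)c1)cc2=O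
A1 | alternative 1 | 3-ethoxycyclobut-2-en-1-one | CCOC1=CC(=O)C1
A2 | alternative 1 | triisopropyl[(5-methylhex-4-en-1-yn-1-yl)oxy]silane | CC(C)=CCC#CO[Si](C(C)C)(C(C)C)C(C)C
A3 | alternative 1 | 5-ethoxy-2-(3-methylbut-2-enyl)-3-(triisopropylsilyloxy)phenol | CCOc1cc(O)c(CC=C(C)C)c(O[Si](C(C)C)(C(C)C)C(C)C)c1
A4 | alternative 2 | 3-methoxy-4-(3-methylbut-2-enyl)furan | COc1cocc1CC=C(C)C
A5 | alternative 2 | methyl prop-2-ynoate | COC(=O)C#C
A6 | alternative 2 | methyl 3-hydroxy-4-methoxy-5-(3-methylbut-2-enyl)benzoate | COC(=O)c1cc(O)c(OC)c(CC=C(C)C)c1
A7 | alternative 3 | [3,5-bis(methoxymethoxy)-6-(3-methylbut-2-enyl)-2-(trimethylsilyl)phenyl] trifluoromethanesulfonate | COCOc1cc(OCOC)c(CC=C(C)C)c(OS(=O)(=O)C(F)(F)F)c1[Si](C)(C)C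
A8 | alternative 3 | 3-[4-methoxy-3-(methoxymethoxy)-5-(3-methylbut-2-enyl)phenyl]prop-2-ynoic acid | COCOc1cc(C#CC(=O)O)cc(CC=C(C)C)c1OC
A9 | alternative 3 | 2-[4-methoxy-3-(methoxymethoxy)-5-(3-methylbut-2-enyl)phenyl]-5,7-bis(methoxymethoxy)-8-(3-methylbut-2-enyl)chromen-4-one | COCOc1cc(OCOC)c(CC=C(C)C)c2oc(-c3cc(OCOC)c(OC)c(CC=C(C)C)c3)cc(=O)c12
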